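**Remark on the chemistry:** decalin carbons carry the locants C1–C10 (C4 gem-dimethyl carbon, C5/C10 ring fusion, C8 methyl-bearing alkene carbon, C9 side-chain carbon); ring C is the dioxane with atoms O1, O2, D3–D6; Cα is the methyl-bearing carbon on D3; L1 (on C9) and L2 (on D6) are the linker carbons. Compounds 3 and 6 are carried as epimer mixtures at centers that are removed later, and 40 as an E/Z mixture drawn E.

## Analysis of the target

Compound 45 is a norsesterterpenoid methyl ester. A trans-fused decalin (ring A: C1–C5, C10; ring B: C5–C10, with a C7=C8 double bond and a methyl on C8) is joined through the two-carbon linker L1–L2 to a 1,2-dioxane (ring C), whose D3 carries the α-methyl ester arm. There are six stereocenters in two clusters: C5 (R), C9 (S) and C10 (R) on the decalin, and Cα (S), D3 (S) and D6 (S) on the peroxide half. In the decalin, 5-H and the C9 side chain both lie on the face opposite the C10 methyl, so the side chain is axial and H9 is syn to the angular methyl. In ring C the D3 arm and the D6 linker are cis, and the Cα methyl and the D3 oxygen are anti along the chain. The two clusters are insulated by L1–L2 and cannot control each other, so each half must be made as a single enantiomer and the halves joined. The O–O bond rules out reducing metals and heterogeneous hydrogenation late in the route. The ester places an acidic Cα–H β to the peroxide (E1cB ring opening), D3–H invites Kornblum–DeLaMare cleavage, and the C7=C8 alkene can migrate or be epoxidised. The hard points are the quaternary carbons C4 and C10 flanking C5, the axial C9 substituent next to C10, and D6, a fully substituted carbon bearing a peroxide oxygen. The strategy rests on ring B: C5, C6, C7=C8 with its methyl, C9 and C10, together with C4 and its two methyl carbons, are the ten carbons of (S)-carvone 1. Its carbonyl carbon is C9, its isopropenyl carbon is C4 and its stereocenter is C5.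

## Retrosynthetic reasoning

**Ester.** The ester of 45 is traced to acid 44, alcohol 42 and silyl ether 41. The carboxyl carbon stays at the alcohol oxidation level until the end, because a carbonyl there makes Cα–H acidic and β to the peroxide; as a silyl ether the arm is inert to the amide base used for the fragment union.

**Linker, L1–L2.** The bond is cut as a double bond (41 from 40; 40 from sulfone 21 and aldehyde 38). This is the middle of the linker, so both partners arrive with all their stereocenters in place. Aldehyde 38 has no α-hydrogen, and in 21 the carbanion is one carbon away from C9. Cutting C9–L1 would force the coupling to create the axial C9 center next to quaternary C10; cutting L2–D6 would ask the coupling to build the quaternary peroxy carbon. The forward sequence is a Julia–Kocienski olefination, then saturation of the new disubstituted alkene by a concerted, metal-free hydrogen transfer that spares O–O and C7=C8.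

**C9–L1.** Sulfone 21 comes from alcohol 19. The C9–L1 bond of 19 is traced, with a 1,3-shift of functionality, to allylic alcohol 15 through ether 17. A [2,3]-Wittig–Still shift moves an oxygen-bound methylene from C7 to C9 on the same face and places the alkene at C7=C8. Alkylation or hydroboration would deliver the equatorial C9 epimer; the suprafacial shift turns an easily set axial C7 carbinol into the axial C9 substituent.

**Oxygen from C9 to C7.** Alcohol 15 comes from epoxy ketone 13 and enone 12 by Wharton transposition. The C9 carbonyl is what 1 supplies; the transposition puts oxygen on C7 and the alkene at C8=C9. The epoxide must lie anti to the C10 methyl, which axial conjugate addition at C7 provides.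

**C1 carbonyl.** Enone 12 comes from dione 8 through triflate 10 and diene 11. The C1 oxygen is removed before the transposition because 8 is a non-enolisable 1,3-diketone that basic peroxide would cleave by retro-Claisen. An enol triflate is chosen over radical deoxygenation, where a C1 radical next to the C9 acyl group could undergo a 1,2-acyl shift.

**Ring A, C3–C4 (key).** Dione 8 is cut at C3–C4 to give 7. This turns the gem-dimethyl carbon C4 back into the isopropenyl group of 1 and C1–C3 into an acryloyl group on C10. The forward reaction must generate a tertiary radical at C4 by hydrogen-atom transfer in the presence of two enones and close ring A on the vinyl ketone. No stereocenter is formed, so the trans fusion is inherited.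

**C10 substituents.** Precursor 7 comes from carbinol 6, and 6 from 3 and acrolein 4 by an aldol addition that forms C10–C1; 3 comes from 1 by methylation. The methyl is introduced first so that the three-carbon electrophile enters anti to the isopropenyl group, leaving methyl syn to it, as a trans fusion requires.

**Aldehyde on D6.** Aldehyde 38 comes from diol 37 by glycol cleavage. The formyl carbon L2 is carried as a 1,2-diol from the point where D6 is created and is revealed last, under neutral conditions.

**Ring C.** Dioxane 36 is opened at O2–D3 to peroxide 34/33 and mesylate 32. The O2–D3 bond forms by intramolecular displacement of a D3 mesylate (inversion), and O1–D6 by perhydrolysis of the trisubstituted epoxide at its tertiary carbon (inversion). Both C–O bonds are thus made by stereospecific substitution at carbons set earlier under reagent control. The intermolecular event is placed on the reactive epoxide and the intramolecular one on the hindered secondary carbon.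

**Cα–D3.** Mesylate 32 comes from 31, 30 and aldol adduct 29, which is cut to aldehyde 26 and oxazolidinone 27. The syn adduct is needed because the D3 oxygen is later replaced with inversion, which turns syn into the anti relationship of 45.

**Epoxide and chain.** Aldehyde 26 comes from 24, 23 and geraniol 22. Asymmetric epoxidation of 22 sets the tertiary carbon that becomes D6, and oxidative cleavage of the distal alkene exposes the carbon that becomes D3. In 22, C3 with its methyl is D6, C4–C6 are D5–D3 and C2 is L2.

## Alternatives that were turned down

**Alternative 1:** Both C–O bonds of ring C (O1–D6 and O2–D3) are disconnected at once, back to the open-chain E,E-diene A2. The forward key step is a sensitised photo-oxygenation, a suprafacial [4+2] peroxide-forming cycloaddition, giving the 3,6-dihydro-1,2-dioxine A1 with the two arms cis because both sit on the outside of the diene.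
- For it: one step writes the whole peroxide ring, no hydroperoxide is handled, no substitution at a hindered carbon is needed, and the 3,6-cis relationship follows from alkene geometry alone. On these points, and on step count for ring C, it is stronger than the present route, which needs twelve steps to reach aldehyde 38.
- Against it: the absolute configuration of D3 and D6 depends on which diene face reacts, and the only control element is the acyclic Cα center, so both cis diastereomers should form. The diene terminus that becomes D6 carries an inward-pointing methyl, which disfavours the s-cis conformer and opens the competing ene pathway. The ring alkene of A1 must still be reduced and the acetoxymethyl arm unmasked and oxidised.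
- Comparison: the chosen route sets D6 and D3 by reagent-controlled reactions (steps 14 and 17) and places its main uncertainty in a ring closure that creates no stereocenter. Alternative 1 also does nothing for the decalin.

**Alternative 2:** Ring B is disconnected at C5–C6 and C9–C10, back to dienophile A4 and silyloxydiene A5. The forward key step is an enantioselective Diels–Alder reaction under a chiral cationic boron Lewis acid, giving cyclohexene A3; the E geometry of A4 becomes the trans relationship of the ester groups on C5 and C10.
- For it: the C10 quaternary center and C5 are set together by a catalyst, either enantiomer is available, and nothing depends on a chiral-pool terpene. In generality it is at least as strong as starting from 1.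
- Against it: in A3, C9 is a bare methylene and the oxygen sits on C7, so the C9 side chain must be introduced next to the quaternary carbon after further redox changes. Ring A is absent: C4 would be built from the C5 ester (two methyl additions, then a C–C bond at a tertiary carbon) and C1–C3 from the C10 ester, which ends in a closure of the same kind as step 4, many steps later. A trisubstituted dienophile with two esters is sluggish and offers the Lewis acid two binding sites, so rate and regiochemistry are open.
- Comparison: 1 supplies C4, C5, the C8 methyl and the C9 carbonyl in one purchased compound, and 7 is reached in three steps.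

**Alternative 3:** The O1–D6 bond is disconnected, back to A7, a D3 hydroperoxide tethered to a 2,2-disubstituted oxetane derived from a chiral-pool tertiary allylic alcohol. The forward key step is activation of the oxetane by a silyl triflate Lewis acid and 6-exo attack of the hydroperoxide at the tertiary carbon with inversion, giving dioxane A6 with a hydroxyethyl arm on D6.
- For it: D6 comes from the chiral pool, the ring closes intramolecularly at the quaternary carbon, no β-hydroxy hydroperoxide needs protection, and A6 already holds both linker carbons. For forming the D6–O bond this is more direct than steps 21–23 here and at least as strong.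
- Against it: it presupposes a secondary hydroperoxide of defined configuration at D3, next to branched Cα, and installing it means an intermolecular SN2 displacement by a peroxide nucleophile at a β-branched secondary carbon. A strong Lewis acid at a tertiary oxetane carbon risks ionisation and loss of configuration. Because A6 holds L1 as well as L2, the union must form C9–L1 and create the axial C9 center next to C10 in the presence of the peroxide.
- Comparison: the chosen route reverses the order at ring C and fixes C9 by a sigmatropic shift (step 11) before the fragments meet, so the coupling (step 26) is an olefination at a non-enolisable aldehyde.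

Key step: step 4

## Route

Step 1
Reactants: 1 (S)-carvone
Product: 3 6-methylcarvone (C6 epimer mixture), via lithium dienolate 2 (not isolated)
Conditions: LDA, THF, −78 °C; then MeI, −78 → 0 °C
Reagents that add atoms: iodomethane, CI
Why: Kinetic α′-deprotonation gives the cross-conjugated lithium dienolate, which is C-methylated (enolate alkylation) at the carbon that becomes C10; its configuration is irrelevant because this carbon is enolised again in step 2.

Step 2
Reactants: 3 6-methylcarvone; 4 acrolein
Product: 6 6-(1-hydroxyallyl)-6-methylcarvone (carbinol epimer mixture), via lithium enolate 5 (not isolated)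
Conditions: LDA, THF, −78 °C; then 4, −78 °C; AcOH quench at −78 °C
Reagents that add atoms: none
Why: The tetrasubstituted lithium enolate adds 1,2 to the aldehyde (aldol addition) on the face anti to the neighbouring isopropenyl group, creating the C10 quaternary center with methyl syn and the three-carbon arm anti to isopropenyl; the carbinol center is removed in step 3, and the cold acidic quench prevents retro-aldol cleavage.

Step 3
Reactants: 6 6-(1-hydroxyallyl)-6-methylcarvone
Product: 7 (5R,6S)-6-acryloyl-6-methylcarvone (acryloyl anti to isopropenyl)
Conditions: Dess–Martin periodinane, CH2Cl2, 0 °C → rt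
Reagents that add atoms: none
Why: Dess–Martin oxidation of the secondary allylic alcohol gives the vinyl ketone under non-basic conditions, so the non-enolisable 1,3-diketone and the Michael acceptor survive; 7 is used at once.

Step 4
Reactants: 7 (5R,6S)-6-acryloyl-6-methylcarvone
Product: 8 (5R,10S)-4,4,8,10-tetramethyl-trans-decal-7-ene-1,9-dione
Conditions: Fe(acac)3 (30 mol %), PhSiH3, EtOH/ethylene glycol (5:1), 60 °C, 0.01 M
Reagents that add atoms: none
Why: Fe(acac)3 (trivalent iron) and PhSiH3 in ethanol form an iron hydride that transfers a hydrogen atom to the terminal carbon of the electron-rich isopropenyl group (Mukaiyama-type hydrogen-atom transfer), giving the tertiary C4 radical. This nucleophilic radical adds to the terminal carbon of the vinyl ketone on C10 (intramolecular Giese addition), forming C3–C4 and closing ring A in a 6-endo-trig mode; the α-keto radical at C2 is then reduced by divalent iron to the enolate and protonated by the solvent. The closest known reaction type is the iron-hydride reductive coupling of unactivated alkenes with enones, run here intramolecularly. No stereocenter is created: C4 becomes the gem-dimethyl carbon, C2 and C3 are methylenes, and the trans ring fusion follows from the anti arrangement of the C5 and C10 substituents set in step 2, both of which can sit equatorial for closure. The step needs chemoselective hydrogen-atom transfer to the isopropenyl alkene over the two electron-poor enone alkenes, which the hydride's preference for electron-rich alkenes and the fast, irreversible ring closure should secure. It needs 6-endo over 5-exo closure, which radical polarity enforces, since attack at the β-carbon gives a stabilised α-keto radical and attack at the α-carbon would give a primary radical. High dilution suppresses intermolecular addition to the acryloyl group.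

Step 5
Reactants: 8 (5R,10S)-4,4,8,10-tetramethyl-trans-decal-7-ene-1,9-dione
Product: 10 9-oxo-4,4,8,10-tetramethyl-trans-decal-1,7-dien-1-yl triflate, via potassium enolate 9 (not isolated)
Conditions: KHMDS, THF, −78 °C; then PhNTf2, −78 → 0 °C
Reagents that add atoms: N-phenylbis(trifluoromethanesulfonimide), O=S(=O)(N(c1ccccc1)S(=O)(=O)C(F)(F)F)C(F)(F)F
Why: Only the C1 carbonyl has α-hydrogens (on C2), the enone being deprotonable only at its slow γ-position, so the hindered amide base gives the C1 enolate, which is O-sulfonylated (enol triflate formation).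

Step 6
Reactants: 10 enol triflate
Product: 11 4,4,8,10-tetramethyl-trans-decal-1,7-dien-9-one
Conditions: Pd(OAc)2 (5 mol %), PPh3, Bu3N, HCO2H, DMF, 60 °C
Reagents that add atoms: none
Why: Cacchi-type reduction: oxidative addition of the enol triflate to zerovalent palladium (formed from Pd(OAc)2 and PPh3), formate exchange, loss of CO2 and C–H reductive elimination replace the triflate by hydrogen without touching the enone.

Step 7
Reactants: 11 dienone
Product: 12 (5R,10R)-4,4,8,10-tetramethyl-trans-decal-7-en-9-one
Conditions: H2 (1 atm), RhCl(PPh3)3 (10 mol %), benzene/EtOH, rt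
Reagents that add atoms: none
Why: Homogeneous hydrogenation with RhCl(PPh3)3 saturates the isolated cis-disubstituted C1=C2 bond and leaves the trisubstituted conjugated C7=C8 bond, the same selectivity that distinguishes the two alkenes of 1.

Step 8
Reactants: 12 enone
Product: 13 7,8-epoxy-4,4,8,10-tetramethyl-trans-decalin-9-one (epoxide anti to the C10 methyl)
Conditions: 30 % H2O2, NaOH, MeOH, 0 °C → rt
Reagents that add atoms: hydrogen peroxide, OO
Why: Weitz–Scheffer epoxidation: hydroperoxide anion adds to C7 along the axial path that leads to a chair enolate, which is the face opposite the axial C10 methyl, and the enolate closes onto oxygen on the same face, so the epoxide is anti to the angular methyl.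

Step 9
Reactants: 13 epoxy ketone
Product: 15 4,4,8,10-tetramethyl-trans-decal-8-en-7-ol (7-OH anti to the C10 methyl), via epoxy hydrazone 14 (not isolated)
Conditions: N2H4·H2O, AcOH, MeOH, 0 °C → rt
Reagents that add atoms: none
Why: Wharton transposition: the epoxy hydrazone fragments to a vinyl diazene that loses N2, leaving the C8=C9 alkene and the C7 hydroxyl, whose C–O bond and axial configuration are untouched.

Step 10
Reactants: 15 allylic alcohol
Product: 17 7-(tributylstannylmethoxy)-4,4,8,10-tetramethyl-trans-decal-8-ene, via potassium alkoxide 16 (not isolated)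
Conditions: KH, THF, 0 °C; then Bu3SnCH2I, 0 °C → rt
Reagents that add atoms: tributyl(iodomethyl)stannane, CCCC[Sn](CCCC)(CCCC)CI
Why: Williamson etherification of the potassium alkoxide with the primary iodide installs the stannylmethyl group needed for the Still variant of the Wittig rearrangement.

Step 11
Reactants: 17 stannylmethyl ether
Product: 19 (5R,9S,10R)-9-(hydroxymethyl)-4,4,8,10-tetramethyl-trans-decal-7-ene (CH2OH anti to the C10 methyl), via lithiomethyl ether 18 (not isolated)
Conditions: n-BuLi, THF, −78 → −20 °C
Reagents that add atoms: none
Why: Tin–lithium exchange gives the α-alkoxymethyllithium, which undergoes the [2,3]-Wittig–Still rearrangement through a five-membered envelope transition state; the axial C7–O bond delivers the methylene to C9 on the same face (anti to the C10 methyl), which sets C9, and the alkene moves to C7=C8.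

Step 12
Reactants: 19 homoallylic alcohol
Product: 20 1-phenyl-1H-tetrazol-5-yl sulfide of 19
Conditions: 1-phenyl-1H-tetrazole-5-thiol, PPh3, DIAD, THF, 0 °C → rt
Reagents that add atoms: 1-phenyl-1H-tetrazole-5-thiol, Sc1nnnn1-c1ccccc1
Why: Mitsunobu thioetherification of the primary alcohol with the acidic tetrazolethiol takes place at the CH2 group and does not involve C9.

Step 13
Reactants: 20 sulfide
Product: 21 1-phenyl-1H-tetrazol-5-yl sulfone
Conditions: (NH4)6Mo7O24·4H2O (10 mol %), 30 % H2O2, EtOH, 0 °C → rt
Reagents that add atoms: hydrogen peroxide, OO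
Why: Molybdate-catalysed peroxide oxidation takes sulfur to the sulfone much faster than it epoxidises the hindered trisubstituted alkene, giving the Julia–Kocienski donor.

Step 14
Reactants: 22 geraniol
Product: 23 (2S,3S)-2,3-epoxygeraniol
Conditions: Ti(OiPr)4 (5 mol %), L-(+)-diethyl tartrate (6 mol %), t-BuOOH, 4 Å molecular sieves, CH2Cl2, −20 °C
Reagents that add atoms: tert-butyl hydroperoxide, CC(C)(C)OO
Why: Sharpless asymmetric epoxidation of the E allylic alcohol with the L-(+)-tartrate ligand gives the (2S,3S)-epoxide; this sets under reagent control the tertiary carbon that becomes D6, and the remote alkene is not touched.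

Step 15
Reactants: 23 (2S,3S)-2,3-epoxygeraniol
Product: 24 tert-butyldimethylsilyl ether of 23
Conditions: TBSCl, imidazole, CH2Cl2, 0 °C → rt
Reagents that add atoms: tert-butyldimethylsilyl chloride, CC(C)(C)[Si](C)(C)Cl
Why: Silylation of the primary alcohol protects it for the enolate and hydride steps that follow.

Step 16
Reactants: 24 silyl ether
Product: 26 (4S,5S)-6-(tert-butyldimethylsilyloxy)-4,5-epoxy-4-methylhexanal, via ozonide 25 (not isolated)
Conditions: O3, CH2Cl2, −78 °C; then PPh3, −78 °C → rt
Reagents that add atoms: ozone, [O-][O+]=O
Why: Ozonolysis with reductive work-up cleaves the remaining trisubstituted alkene to the aldehyde carbon that becomes D3; the epoxide and silyl ether are inert to ozone.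

Step 17
Reactants: 26 epoxy aldehyde; 27 (S)-4-benzyl-3-propionyloxazolidin-2-one
Product: 29 (2S,3R)-syn aldol adduct (N-acyl oxazolidinone), via dibutylboron Z-enolate 28 (not isolated)
Conditions: Bu2BOTf, i-Pr2NEt, CH2Cl2, 0 °C; then 26, −78 → 0 °C; pH 7 buffer, MeOH, 30 % H2O2, 0 °C
Reagents that add atoms: none
Why: Evans syn aldol: the Z boron enolate reacts through a Zimmerman–Traxler chair with the benzyl group of the auxiliary shielding one enolate face, giving the (2S,3R) syn adduct; this sets Cα in its final configuration and D3 as the carbinol that is inverted later.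

Step 18
Reactants: 29 aldol adduct
Product: 30 (2R,3R,6S,7S)-8-(tert-butyldimethylsilyloxy)-6,7-epoxy-2,6-dimethyloctane-1,3-diol
Conditions: LiBH4, MeOH, THF, 0 °C
Reagents that add atoms: none
Why: Reductive cleavage of the imide with LiBH4 gives the primary alcohol without epimerising Cα and releases the auxiliary; the trisubstituted epoxide is not opened at 0 °C.

Step 19
Reactants: 30 diol
Product: 31 1-O-tert-butyldiphenylsilyl ether of 30
Conditions: TBDPSCl, imidazole, CH2Cl2, 0 °C
Reagents that add atoms: tert-butyldiphenylsilyl chloride, CC(C)(C)[Si](Cl)(c1ccccc1)c1ccccc1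
Why: The bulky silyl chloride reacts selectively with the primary hydroxyl of the 1,3-diol (selective silylation), leaving the D3 hydroxyl free.

Step 20
Reactants: 31 secondary alcohol
Product: 32 D3 methanesulfonate of 31
Conditions: MsCl, Et3N, CH2Cl2, 0 °C
Reagents that add atoms: methanesulfonyl chloride, CS(=O)(=O)Cl
Why: Sulfonylation turns the D3 hydroxyl into a leaving group with retention, so that the later displacement inverts it.

Step 21
Reactants: 32 epoxy mesylate
Product: 33 D6 tertiary hydroperoxide with a free neighbouring secondary hydroxyl
Conditions: H2O2 (anhydrous, in Et2O), H3PMo12O40 (5 mol %), Et2O, rt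
Reagents that add atoms: hydrogen peroxide, OO
Why: Molybdenum-catalysed perhydrolysis of the trisubstituted epoxide: the activated epoxide is opened by H2O2 at the tertiary carbon with inversion (borderline SN2), creating the D6–O1 bond in the target configuration and leaving the neighbouring secondary hydroxyl; the mesylate and silyl ethers should be inert to the ethereal medium.

Step 22
Reactants: 33 hydroxy hydroperoxide
Product: 34 bis(triethylsilyl) derivative (silyl peroxide and silyl ether)
Conditions: TESOTf, 2,6-lutidine, CH2Cl2, −78 → 0 °C
Reagents that add atoms: triethylsilyl trifluoromethanesulfonate, CC[Si](CC)(CC)OS(=O)(=O)C(F)(F)F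
Why: The silyl triflate caps both the hydroperoxide and the β-hydroxyl (silylation), so that no free β-hydroxy hydroperoxide is exposed to base, which would invite C–C fragmentation.

Step 23
Reactants: 34 silyl peroxide mesylate
Product: 36 3,6-cis-1,2-dioxane with its three silyl ethers, via tetrabutylammonium peroxide 35 (not isolated)
Conditions: TBAF (1.05 equiv), THF, −20 → 0 °C
Reagents that add atoms: none
Why: Fluoride cleaves the labile O–O–Si bond first and frees the peroxide anion, which displaces the secondary mesylate in a 6-exo-tet intramolecular SN2 reaction (alkylation of a peroxide anion); inversion at D3 gives the cis-3,6 ring with Cα and D3 anti, and the weakly basic α-effect nucleophile favours substitution over elimination.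

Step 24
Reactants: 36 silylated dioxane
Product: 37 dioxane 1,2-diol (primary tert-butyldiphenylsilyl ether retained)
Conditions: CSA (cat.), MeOH/CH2Cl2, 0 °C
Reagents that add atoms: none
Why: Mild acid methanolysis removes the secondary triethylsilyl and primary tert-butyldimethylsilyl ethers and leaves the more robust tert-butyldiphenylsilyl ether and the dialkyl peroxide (selective desilylation).

Step 25
Reactants: 37 diol
Product: 38 dioxane aldehyde (formyl and methyl on D6)
Conditions: NaIO4, THF/pH 7 buffer, 0 °C → rt
Reagents that add atoms: none
Why: Periodate glycol cleavage excises the terminal carbon and turns the carbinol carbon on D6 into the aldehyde (L2) under neutral conditions that the peroxide tolerates; the aldehyde has no α-hydrogen and cannot epimerise.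

Step 26
Reactants: 21 sulfone; 38 dioxane aldehyde
Product: 40 coupled L1=L2 alkene (E/Z mixture), via potassium sulfonyl carbanion 39 (not isolated)
Conditions: KHMDS, THF, −78 °C; then 38, −78 °C → rt
Reagents that add atoms: none
Why: Julia–Kocienski olefination: the metalated sulfone adds to the non-enolisable aldehyde, and Smiles rearrangement with loss of SO2 and the tetrazolone gives the L1=L2 alkene; the alkene geometry is irrelevant, and pre-forming the carbanion keeps free base away from the peroxide.

Step 27
Reactants: 40 alkene
Product: 41 saturated silyl ether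
Conditions: KO2CN=NCO2K (excess, portionwise), AcOH, pyridine/MeOH, 0 °C → rt
Reagents that add atoms: none
Why: Diimide, formed in the flask, transfers two hydrogens in a concerted syn addition to the 1,2-disubstituted linker alkene; it does not cleave O–O bonds and should react far more slowly with the hindered trisubstituted C7=C8 alkene.

Step 28
Reactants: 41 silyl ether
Product: 42 primary alcohol
Conditions: TBAF, AcOH, THF, rt
Reagents that add atoms: none
Why: Buffered fluoride removes the primary silyl ether (desilylation) without base-induced Kornblum–DeLaMare cleavage of the peroxide.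

Step 29
Reactants: 42 primary alcohol
Product: 44 carboxylic acid, via aldehyde 43 (not isolated)
Conditions: TEMPO (cat.), PhI(OAc)2, MeCN/H2O, rt
Reagents that add atoms: water, O
Why: Oxoammonium-mediated oxidation takes the primary alcohol through the aldehyde hydrate to the acid under near-neutral conditions, which avoids epimerisation at Cα and β-elimination of the peroxide.

Step 30
Reactants: 44 carboxylic acid
Product: 45 methyl (2S)-2-[(3S,6S)-6-methyl-6-{2-[(5R,9S,10R)-4,4,8,10-tetramethyl-trans-decal-7-en-9-yl]ethyl}-1,2-dioxan-3-yl]propanoate
Conditions: TMSCHN2, MeOH/toluene, 0 °C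
Reagents that add atoms: trimethylsilyldiazomethane, C[Si](C)(C)C=[N+]=[N-]
Why: Esterification with trimethylsilyldiazomethane in methanol methylates the acid without base and gives 45.

## Compound list

1 | (S)-carvone, (5S)-2-methyl-5-(prop-1-en-2-yl)cyclohex-2-en-1-one | CC1=CC[C@@H](CC1=O)C(C)=C | starting material
2 | lithium cross-conjugated dienolate of 1 | [Li]OC1=C[C@@H](C(C)=C)CC=C1C | intermediate (not isolated)
3 | 6-methylcarvone, (5S)-2,6-dimethyl-5-(prop-1-en-2-yl)cyclohex-2-en-1-one, both C6 epimers | CC1=CC[C@@H](C(C)C1=O)C(C)=C | intermediate
4 | acrolein (prop-2-enal) | C=CC=O | starting material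
5 | lithium enolate of 3 | [Li]OC1=C(C)[C@@H](C(C)=C)CC=C1C | intermediate (not isolated)
6 | (5R,6S)-6-(1-hydroxyprop-2-en-1-yl)-2,6-dimethyl-5-(prop-1-en-2-yl)cyclohex-2-en-1-one, both carbinol epimers, arm anti to isopropenyl | C=CC(O)[C@@]1(C)C(=O)C(C)=CC[C@@H]1C(C)=C | intermediate
7 | (5R,6S)-6-acryloyl-2,6-dimethyl-5-(prop-1-en-2-yl)cyclohex-2-en-1-one (6-acryloyl-6-methylcarvone, acryloyl anti to isopropenyl) | C=CC(=O)[C@@]1(C)C(=O)C(C)=CC[C@@H]1C(C)=C | intermediate
8 | (5R,10S)-4,4,8,10-tetramethyl-trans-decal-7-ene-1,9-dione (5-H anti to 10-CH3) | O=C1C(C)=CC[C@@H]2C(C)(C)CCC(=O)[C@]21C | intermediate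
9 | potassium C1 enolate of 8 | O=C1C(C)=CC[C@@H]2C(C)(C)CC=C(O[K])[C@]21C | intermediate (not isolated)
10 | 9-oxo-4,4,8,10-tetramethyl-trans-decal-1,7-dien-1-yl trifluoromethanesulfonate | O=C1C(C)=CC[C@@H]2C(C)(C)CC=C(OS(=O)(=O)C(F)(F)F)[C@]21C | intermediate
11 | 4,4,8,10-tetramethyl-trans-decal-1,7-dien-9-one | O=C1C(C)=CC[C@@H]2C(C)(C)CC=C[C@]21C | intermediate
12 | (5R,10R)-4,4,8,10-tetramethyl-trans-decal-7-en-9-one | O=C1C(C)=CC[C@@H]2C(C)(C)CCC[C@]21C | intermediate
13 | 7,8-epoxy-4,4,8,10-tetramethyl-trans-decalin-9-one, epoxide anti to 10-CH3 | O=C1[C@@]2(C)O[C@H]2C[C@@H]3C(C)(C)CCC[C@]31C | intermediate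
14 | hydrazone of 13 | NN=C1[C@@]2(C)O[C@H]2C[C@@H]3C(C)(C)CCC[C@]31C | intermediate (not isolated)
15 | 4,4,8,10-tetramethyl-trans-decal-8-en-7-ol, 7-OH axial and anti to 10-CH3 | O[C@H]1C[C@@H]2C(C)(C)CCC[C@@]2(C)C=C1C | intermediate
16 | potassium alkoxide of 15 | [K]O[C@H]1C[C@@H]2C(C)(C)CCC[C@@]2(C)C=C1C | intermediate (not isolated)
17 | 7-(tributylstannylmethoxy)-4,4,8,10-tetramethyl-trans-decal-8-ene | CCCC[Sn](CCCC)(CCCC)CO[C@H]1C[C@@H]2C(C)(C)CCC[C@@]2(C)C=C1C | intermediate
18 | 7-(lithiomethoxy)-4,4,8,10-tetramethyl-trans-decal-8-ene | [Li]CO[C@H]1C[C@@H]2C(C)(C)CCC[C@@]2(C)C=C1C | intermediate (not isolated)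
19 | (5R,9S,10R)-9-(hydroxymethyl)-4,4,8,10-tetramethyl-trans-decal-7-ene, CH2OH anti to 10-CH3 | OC[C@H]1C(C)=CC[C@@H]2C(C)(C)CCC[C@]21C | intermediate
20 | 5-{[(5R,9S,10R)-4,4,8,10-tetramethyl-trans-decal-7-en-9-yl]methylsulfanyl}-1-phenyl-1H-tetrazole | c1ccc(cc1)-n1nnnc1SC[C@H]1C(C)=CC[C@@H]2C(C)(C)CCC[C@]21C | intermediate
21 | 5-{[(5R,9S,10R)-4,4,8,10-tetramethyl-trans-decal-7-en-9-yl]methylsulfonyl}-1-phenyl-1H-tetrazole | O=S(=O)(C[C@H]1C(C)=CC[C@@H]2C(C)(C)CCC[C@]21C)c1nnnn1-c1ccccc1 | intermediate
22 | geraniol, (2E)-3,7-dimethylocta-2,6-dien-1-ol | CC(C)=CCC/C(C)=C/CO | starting material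
23 | (2S,3S)-2,3-epoxygeraniol | CC(C)=CCC[C@@]1(C)[C@H](CO)O1 | intermediate
24 | tert-butyldimethylsilyl ether of 23 | CC(C)=CCC[C@@]1(C)[C@H](CO[Si](C)(C)C(C)(C)C)O1 | intermediate
25 | secondary ozonide (1,2,4-trioxolane) of 24 | CC1(C)OOC(O1)CC[C@@]2(C)[C@H](CO[Si](C)(C)C(C)(C)C)O2 | intermediate (not isolated)
26 | (4S,5S)-6-(tert-butyldimethylsilyloxy)-4,5-epoxy-4-methylhexanal | O=CCC[C@@]1(C)[C@H](CO[Si](C)(C)C(C)(C)C)O1 | intermediate
27 | (S)-4-benzyl-3-propionyloxazolidin-2-one | CCC(=O)N1[C@@H](Cc2ccccc2)COC1=O | starting material
28 | dibutylboron Z-enolate of 27 | C/C=C(\OB(CCCC)CCCC)N1[C@@H](Cc2ccccc2)COC1=O | intermediate (not isolated)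
29 | (4S)-4-benzyl-3-[(2S,3R,6S,7S)-8-(tert-butyldimethylsilyloxy)-6,7-epoxy-3-hydroxy-2,6-dimethyloctanoyl]oxazolidin-2-one | O=C1OC[C@H](Cc2ccccc2)N1C(=O)[C@@H](C)[C@H](O)CC[C@@]1(C)[C@H](CO[Si](C)(C)C(C)(C)C)O1 | intermediate
30 | (2R,3R,6S,7S)-8-(tert-butyldimethylsilyloxy)-6,7-epoxy-2,6-dimethyloctane-1,3-diol | OC[C@@H](C)[C@H](O)CC[C@@]1(C)[C@H](CO[Si](C)(C)C(C)(C)C)O1 | intermediate
31 | 1-O-tert-butyldiphenylsilyl ether of 30 (D3 hydroxyl free) | CC(C)(C)[Si](OC[C@@H](C)[C@H](O)CC[C@@]1(C)[C@H](CO[Si](C)(C)C(C)(C)C)O1)(c1ccccc1)c1ccccc1 | intermediate
32 | D3 methanesulfonate of 31 | CC(C)(C)[Si](OC[C@@H](C)[C@H](OS(C)(=O)=O)CC[C@@]1(C)[C@H](CO[Si](C)(C)C(C)(C)C)O1)(c1ccccc1)c1ccccc1 | intermediate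
33 | open-chain D6 tertiary hydroperoxide (D6 inverted relative to 32) with secondary hydroxyl on the neighbouring carbon, D3 mesylate retained | CC(C)(C)[Si](OC[C@@H](C)[C@H](OS(C)(=O)=O)CC[C@@](C)(OO)[C@@H](O)CO[Si](C)(C)C(C)(C)C)(c1ccccc1)c1ccccc1 | intermediate
34 | bis(triethylsilyl) derivative of 33 (triethylsilyl peroxide and triethylsilyl ether) | CC(C)(C)[Si](OC[C@@H](C)[C@H](OS(C)(=O)=O)CC[C@@](C)(OO[Si](CC)(CC)CC)[C@@H](O[Si](CC)(CC)CC)CO[Si](C)(C)C(C)(C)C)(c1ccccc1)c1ccccc1 | intermediate
35 | tetrabutylammonium salt of the D6 peroxide anion from 34 | CCCC[N+](CCCC)(CCCC)CCCC.CC(C)(C)[Si](OC[C@@H](C)[C@H](OS(C)(=O)=O)CC[C@@](C)(O[O-])[C@@H](O[Si](CC)(CC)CC)CO[Si](C)(C)C(C)(C)C)(c1ccccc1)c1ccccc1 | intermediate (not isolated)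
36 | 3,6-cis-1,2-dioxane: D3 bears the (tert-butyldiphenylsilyloxy)propan-2-yl arm, D6 bears methyl and a 1-(triethylsilyloxy)-2-(tert-butyldimethylsilyloxy)ethyl group; Cα, D3, D6 as in 45 | CC(C)(C)[Si](OC[C@@H](C)[C@@H]1CC[C@](C)([C@@H](O[Si](CC)(CC)CC)CO[Si](C)(C)C(C)(C)C)OO1)(c1ccccc1)c1ccccc1 | intermediate
37 | dioxane 1,2-diol from 36 (tert-butyldiphenylsilyl ether retained) | CC(C)(C)[Si](OC[C@@H](C)[C@@H]1CC[C@](C)([C@@H](O)CO)OO1)(c1ccccc1)c1ccccc1 | intermediate
38 | dioxane aldehyde: D6 bears methyl and formyl, D3 the silyloxypropan-2-yl arm, arms cis | CC(C)(C)[Si](OC[C@@H](C)[C@@H]1CC[C@](C)(C=O)OO1)(c1ccccc1)c1ccccc1 | intermediate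
39 | potassium α-sulfonyl carbanion of 21 | [K]C([C@H]1C(C)=CC[C@@H]2C(C)(C)CCC[C@]21C)S(=O)(=O)c1nnnn1-c1ccccc1 | intermediate (not isolated)
40 | coupled alkene, L1=L2 (drawn E), silyl ether | CC(C)(C)[Si](OC[C@@H](C)[C@@H]1CC[C@](C)(/C=C/[C@H]2C(C)=CC[C@@H]3C(C)(C)CCC[C@]32C)OO1)(c1ccccc1)c1ccccc1 | intermediate
41 | saturated tert-butyldiphenylsilyl ether, all six stereocenters as in 45 | CC(C)(C)[Si](OC[C@@H](C)[C@@H]1CC[C@](C)(CC[C@H]2C(C)=CC[C@@H]3C(C)(C)CCC[C@]32C)OO1)(c1ccccc1)c1ccccc1 | intermediate
42 | primary alcohol from 41 | OC[C@@H](C)[C@@H]1CC[C@](C)(CC[C@H]2C(C)=CC[C@@H]3C(C)(C)CCC[C@]32C)OO1 | intermediate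
43 | aldehyde from 42 | O=C[C@@H](C)[C@@H]1CC[C@](C)(CC[C@H]2C(C)=CC[C@@H]3C(C)(C)CCC[C@]32C)OO1 | intermediate (not isolated)
44 | carboxylic acid corresponding to 45 | OC(=O)[C@@H](C)[C@@H]1CC[C@](C)(CC[C@H]2C(C)=CC[C@@H]3C(C)(C)CCC[C@]32C)OO1 | intermediate
45 | methyl (2S)-2-[(3S,6S)-6-methyl-6-{2-[(5R,9S,10R)-4,4,8,10-tetramethyl-trans-decal-7-en-9-yl]ethyl}-1,2-dioxan-3-yl]propanoate | COC(=O)[C@@H](C)[C@@H]1CC[C@](C)(CC[C@H]2C(C)=CC[C@@H]3C(C)(C)CCC[C@]32C)OO1 | target

## Step count and least certain steps

Total step count: 30. Longest linear sequence: 18 steps (steps 1–13 and 26–30, from 1). The dioxane branch from 22 is 12 steps (14–25) before the union.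

**Step 4 (key step).** The most likely failures are hydrogen-atom transfer to the acryloyl alkene, or reduction of the tertiary radical before it cyclises (the isopropenyl group is merely hydrogenated), together with intermolecular radical addition to the vinyl ketone. The acryloyl group is the most reactive acceptor in the molecule, and closure needs both arms equatorial. The fallback separates radical generation from hydride chemistry. It sets out from 7: HBr (2 equiv, CH2Cl2, −20 °C) adds in the Markovnikov sense to the isopropenyl group and conjugately to the vinyl ketone to give the dibromide F1. Et3N (0 °C) eliminates HBr only from the β-bromo ketone and gives the tertiary bromide F2. Bu3SnH/AIBN (benzene, 80 °C, slow addition) generates the same C4 radical by bromine abstraction; 6-endo closure and hydrogen transfer from tin bring the route back at 8.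

**Step 23.** Elimination of the mesylate toward D4 or Cα may compete with substitution, because the electrophilic carbon is secondary and β-branched. Desilylation of the neighbouring silyl ether before ring closure could also be followed by fragmentation. The fallback replaces substitution by conjugate addition. It sets out from 26: Wittig olefination with methyl 2-(triphenylphosphoranylidene)propanoate (CH2Cl2, rt) gives the E enoate F3. Perhydrolysis as in step 21 gives the hydroperoxide F4. Et2NH in CF3CH2OH closes ring C by intramolecular oxa-Michael addition to the dioxane ester F5, obtained as a mixture at D3 and Cα from which the isomer with the target configuration is separated. CSA/MeOH gives the diol F6 and NaIO4 the aldehyde ester F7. Julia–Kocienski coupling with the pre-formed anion of 21 gives the alkene ester F8, and diimide reduction as in step 27 returns the route at 45.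

**Step 21.** Configuration at D6 may erode through an open tertiary cation, the epoxide may rearrange to a carbonyl compound (Meinwald), or the primary silyl ether may be lost in the acidic peroxide medium. The fallback reverses the order of the two C–O bond formations. It sets out from 32: the cesium salt of 2-methoxyprop-2-yl hydroperoxide (CsOH, DMF, 0 °C) displaces the mesylate with inversion at D3 to give the peroxyketal F9. CSA in MeOH/CH2Cl2 unmasks the hydroperoxy epoxide F10, which opens the epoxide at D6 in an acid-promoted 6-exo closure with inversion and loses the primary silyl ether in the same flask. The route is rejoined at 37.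

**Step 11.** A [1,2]-shift or simple protonation of the carbanion may compete with the [2,3] pathway, because the C9 terminus lies next to quaternary C10. The fallback uses a neutral [2,3] rearrangement without tin or strong base. It sets out from 15: heating with N,N-dimethylformamide dimethyl acetal (xylene, 140 °C, removal of MeOH) effects the Büchi rearrangement through an alkoxy(amino)carbene, delivering the carbamoyl carbon to C9 on the same face to give the amide F11. LiH2NBH3 (THF, 0 °C → rt) reduces the amide to the primary alcohol, and the route is rejoined at 19.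

**Step 26.** Addition of the hindered carbanion to the α-quaternary aldehyde may be slow, so that self-condensation of the sulfone or base-induced decomposition of the peroxide aldehyde takes over. The fallback changes the olefination partner to a more nucleophilic phosphorus ylide. It sets out from 19: I2, PPh3 and imidazole give the iodide F12, and PPh3 (MeCN, 80 °C) gives the phosphonium iodide F13. NaHMDS (THF, −78 °C) followed by 38 gives the Z alkene F14. Diimide reduction as in step 27 returns the route at 41.

**Step 9.** Hydrazone formation may be slow at a ketone flanked by two fully substituted carbons, allowing hydrazine to open the epoxide or the intermediate to collapse by other paths. The fallback is a radical transposition. It sets out from 13: NaBH4 (MeOH, 0 °C) gives the epoxy alcohol F15 (either C9 epimer serves). 1,1′-Thiocarbonyldiimidazole (DMAP, CH2Cl2, 40 °C) gives the thiocarbonylimidazolide F16. Bu3SnH/AIBN (benzene, 80 °C) generates the C9 radical, which opens the epoxide to the C7 alkoxy radical and, after hydrogen transfer, returns the route at 15 with the C7–O bond unchanged.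

## Further compounds

F1 | step 4 | (5S,6S)-6-(3-bromopropanoyl)-5-(2-bromopropan-2-yl)-2,6-dimethylcyclohex-2-en-1-one | BrCCC(=O)[C@@]1(C)C(=O)C(C)=CC[C@@H]1C(C)(C)Br
F2 | step 4 | (5S,6S)-6-acryloyl-5-(2-bromopropan-2-yl)-2,6-dimethylcyclohex-2-en-1-one | C=CC(=O)[C@@]1(C)C(=O)C(C)=CC[C@@H]1C(C)(C)Br
F3 | step 23 | methyl (2E,6S,7S)-8-(tert-butyldimethylsilyloxy)-6,7-epoxy-2,6-dimethyloct-2-enoate | COC(=O)/C(C)=C/CC[C@@]1(C)[C@H](CO[Si](C)(C)C(C)(C)C)O1
F4 | step 23 | methyl (2E)-8-(tert-butyldimethylsilyloxy)-6-hydroperoxy-7-hydroxy-2,6-dimethyloct-2-enoate (D6 inverted) | COC(=O)/C(C)=C/CC[C@@](C)(OO)[C@@H](O)CO[Si](C)(C)C(C)(C)C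
F5 | step 23 | methyl ester dioxane with 1-hydroxy-2-(tert-butyldimethylsilyloxy)ethyl on D6, target configuration at Cα, D3, D6 | COC(=O)[C@@H](C)[C@@H]1CC[C@](C)([C@@H](O)CO[Si](C)(C)C(C)(C)C)OO1
F6 | step 23 | methyl ester dioxane 1,2-diol | COC(=O)[C@@H](C)[C@@H]1CC[C@](C)([C@@H](O)CO)OO1
F7 | step 23 | methyl ester dioxane aldehyde (formyl on D6) | COC(=O)[C@@H](C)[C@@H]1CC[C@](C)(C=O)OO1
F8 | step 23 | L1=L2 alkene analogue of 45 (drawn E) | COC(=O)[C@@H](C)[C@@H]1CC[C@](C)(/C=C/[C@H]2C(C)=CC[C@@H]3C(C)(C)CCC[C@]32C)OO1
F9 | step 21 | D3 (2-methoxyprop-2-yl)peroxy epoxide (D3 inverted relative to 32) | CC(C)(C)[Si](OC[C@@H](C)[C@@H](OOC(C)(C)OC)CC[C@@]1(C)[C@H](CO[Si](C)(C)C(C)(C)C)O1)(c1ccccc1)c1ccccc1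
F10 | step 21 | D3 hydroperoxy epoxide | CC(C)(C)[Si](OC[C@@H](C)[C@@H](OO)CC[C@@]1(C)[C@H](CO[Si](C)(C)C(C)(C)C)O1)(c1ccccc1)c1ccccc1
F11 | step 11 | N,N-dimethyl (5R,10R)-4,4,8,10-tetramethyl-trans-decal-7-ene-9-carboxamide, carbamoyl anti to 10-CH3 | CN(C)C(=O)[C@H]1C(C)=CC[C@@H]2C(C)(C)CCC[C@]21C
F12 | step 26 | 9-(iodomethyl)-4,4,8,10-tetramethyl-trans-decal-7-ene | IC[C@H]1C(C)=CC[C@@H]2C(C)(C)CCC[C@]21C
F13 | step 26 | triphenyl{[4,4,8,10-tetramethyl-trans-decal-7-en-9-yl]methyl}phosphonium iodide | [I-].c1ccccc1[P+](C[C@H]1C(C)=CC[C@@H]2C(C)(C)CCC[C@]21C)(c1ccccc1)c1ccccc1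
F14 | step 26 | Z isomer of 40 | CC(C)(C)[Si](OC[C@@H](C)[C@@H]1CC[C@](C)(/C=C\[C@H]2C(C)=CC[C@@H]3C(C)(C)CCC[C@]32C)OO1)(c1ccccc1)c1ccccc1
F15 | step 9 | 7,8-epoxy-4,4,8,10-tetramethyl-trans-decalin-9-ol (C9 epimers) | OC1[C@@]2(C)O[C@H]2C[C@@H]3C(C)(C)CCC[C@]31C
F16 | step 9 | O-(7,8-epoxy-4,4,8,10-tetramethyl-trans-decalin-9-yl) 1H-imidazole-1-carbothioate | S=C(OC1[C@@]2(C)O[C@H]2C[C@@H]3C(C)(C)CCC[C@]31C)n1ccnc1
A1 | alternative 1 | 3,6-cis-3,6-dihydro-1,2-dioxine with acetoxymethyl and methyl on D6 and the silyloxypropan-2-yl arm on D3 | CC(=O)OC[C@@]1(C)C=C[C@@H]([C@H](C)CO[Si](C)(C)C(C)(C)C)OO1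
A2 | alternative 1 | (2E,4E)-6-methyl-7-(tert-butyldimethylsilyloxy)-2-methylhepta-2,4-dien-1-yl acetate (diene precursor) | CC(=O)OC/C(C)=C/C=C/[C@H](C)CO[Si](C)(C)C(C)(C)C
A3 | alternative 2 | dimethyl trans-1,3-dimethyl-4-(tert-butyldimethylsilyloxy)cyclohex-3-ene-1,6-dicarboxylate | COC(=O)[C@H]1CC(O[Si](C)(C)C(C)(C)C)=C(C)C[C@]1(C)C(=O)OC
A4 | alternative 2 | dimethyl mesaconate | COC(=O)/C=C(\C)C(=O)OC
A5 | alternative 2 | 2-(tert-butyldimethylsilyloxy)-3-methylbuta-1,3-diene | C=C(C)C(=C)O[Si](C)(C)C(C)(C)C
A6 | alternative 3 | 3,6-cis-1,2-dioxane with 2-hydroxyethyl and methyl on D6 and the silyloxypropan-2-yl arm on D3 | CC(C)(C)[Si](C)(C)OC[C@@H](C)[C@@H]1CC[C@](C)(CCO)OO1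
A7 | alternative 3 | D3 hydroperoxide tethered to a 2-methyloxetan-2-yl group (oxetane precursor) | CC(C)(C)[Si](C)(C)OC[C@@H](C)[C@@H](OO)CC[C@@]1(C)CCO1
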